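**Retrosynthetic overview**

1. Germacrane numbering is used throughout. Ring A is the carbocycle C1–C10 and ring B is the lactone O–C6–C7–C11–C12. C13 is the exocyclic CH2, C14 the ester carbon and C15 the methyl. The target is traced back by desilylation at O9 and an invertive esterification at C8 with (2R,3R)-2,3-dimethyloxirane-2-carboxylic acid, which leads to the bicyclic 8α-carbinol.
2. The enabling feature is the homoallylic carbinol array O–C8–C7–C11(=C13H2) at the junction of rings A and B. Retro-allylation across C7–C8 moves the alkene into ring B (butenolide C7=C11 carrying C13H2Br) and leaves an open-chain C8 aldehyde. Its three contiguous cis units (C1=C10, oxirane C2–C3, C4=C5) fold the chain for closure.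
3. The open chain comes from a Horner–Wadsworth–Emmons olefination at C1=C10, joining a malate-derived C8–C9–C10–C14 phosphonate to a cis-epoxy aldehyde. That aldehyde comes from asymmetric epoxidation of a (2Z,4Z)-dienol, which is made by Stille coupling at C3–C4.
4. The butenolide vinyl iodide comes from ring-closing metathesis of an acrylate of resolved (3S,4Z)-5-iodohexa-1,4-dien-3-ol, itself made from acrolein and a propynyl Grignard reagent.
5. Order of ring formation: ring B as butenolide (step 6), oxirane C2–C3 (step 9), ring A (step 18). The side-chain oxirane is made separately (step 20).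

Key step: step 18

Remark: CIP descriptors of unchanged centres switch in places only because substituent priorities change, for example at C6 after the Stille coupling and at C7 between the free C8 carbinol and its ester.

Step 1
Reactants: 1 2-(bromomethyl)prop-2-enoic acid; 2 4-methoxybenzyl alcohol
Product: 4 2-{[(4-methoxybenzyl)oxy]methyl}prop-2-enoic acid, via sodium 4-methoxybenzyl oxide 3 (not isolated)
Conditions: 2, NaH (2.2 equiv), THF, 0 °C; then 1, 0 °C → rt; aq. HCl work-up
Reagents that add atoms: none
Why: Williamson ether synthesis on an activated allylic bromide: the alkoxide 3 displaces bromide from the carboxylate of 1 (direct or addition–elimination attack gives the same ether) and no stereocentre is involved.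

Step 2
Reactants: 5 acrolein; 6 prop-1-yn-1-ylmagnesium bromide
Product: 7 rac-hex-1-en-4-yn-3-ol
Conditions: THF, −78 °C → 0 °C; aqueous work-up
Reagents that add atoms: none
Why: 1,2-Addition of an alkynyl Grignard reagent to an enal, which at low temperature attacks the carbonyl carbon only; the new carbinol centre (C6) is racemic here and is resolved in step 4.

Step 3
Reactants: 7 rac-hex-1-en-4-yn-3-ol
Product: 9 rac-(4Z)-5-iodohexa-1,4-dien-3-ol, via sodium vinylalanate 8 (not isolated)
Conditions: NaAlH2(OCH2CH2OCH3)2, THF, 0 °C → rt; then I2, −78 °C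
Reagents that add atoms: iodine II
Why: Hydroxyl-directed trans-hydroalumination of a propargylic alcohol places aluminium on the distal alkyne carbon (C4) inside the five-membered alanate 8, and iodinolysis with retention should give only the Z vinyl iodide (iodine cis to C6), the isolated vinyl group being inert.

Step 4
Reactants: 9 rac-(4Z)-5-iodohexa-1,4-dien-3-ol
Product: 10 (3S,4Z)-5-iodohexa-1,4-dien-3-ol
Conditions: immobilised Candida antarctica lipase B, vinyl acetate, MTBE, 30 °C, stopped just past half conversion; chromatography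
Reagents that add atoms: none
Why: Lipase-catalysed kinetic resolution by transesterification: by the empirical size rule for secondary alcohols the enantiomer with the small vinyl and the large iodoalkenyl group in the (R) arrangement is acetylated faster, so that the (S)-alcohol, which carries the C6 configuration of the target, should remain.

Step 5
Reactants: 10 (3S,4Z)-5-iodohexa-1,4-dien-3-ol; 4 2-{[(4-methoxybenzyl)oxy]methyl}prop-2-enoic acid
Product: 11 (3S,4Z)-5-iodohexa-1,4-dien-3-yl 2-{[(4-methoxybenzyl)oxy]methyl}prop-2-enoate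
Conditions: EDC·HCl, DMAP (cat.), CH2Cl2, 0 °C → rt
Reagents that add atoms: none
Why: Steglich-type carbodiimide esterification, which acylates oxygen without touching the C6–O bond, so that the configuration is retained.

Step 6
Reactants: 11 (3S,4Z)-5-iodohexa-1,4-dien-3-yl 2-{[(4-methoxybenzyl)oxy]methyl}prop-2-enoate
Product: 12 (5S)-5-[(1Z)-2-iodoprop-1-en-1-yl]-3-{[(4-methoxybenzyl)oxy]methyl}furan-2(5H)-one
Conditions: second-generation Hoveyda–Grubbs catalyst (5 mol %), toluene, 70 °C, argon sparge
Reagents that add atoms: none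
Why: Ring-closing metathesis of an allyl acrylate to a butenolide (ring B): the catalyst loads on the terminal vinyl group and closes on the 1,1-disubstituted acrylate, while the trisubstituted iodoalkene is too hindered to take part and C6 is untouched.

Step 7
Reactants: 13 prop-2-yn-1-ol
Product: 15 (2Z)-3-(tributylstannyl)prop-2-en-1-ol, via lithium vinylalanate 14 (not isolated)
Conditions: LiAlH4, THF, 0 °C → rt; then Bu3SnOTf, −78 °C → rt
Reagents that add atoms: tributyltin trifluoromethanesulfonate CCCC[Sn](CCCC)(CCCC)OS(=O)(=O)C(F)(F)F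
Why: Directed trans-hydroalumination of propargyl alcohol to the cyclic alanate 14 followed by stannylation with retention, which fixes the Z geometry (tin cis to the carbinol carbon).

Step 8
Reactants: 12 (5S)-5-[(1Z)-2-iodoprop-1-en-1-yl]-3-{[(4-methoxybenzyl)oxy]methyl}furan-2(5H)-one; 15 (2Z)-3-(tributylstannyl)prop-2-en-1-ol
Product: 16 (5R)-5-[(1Z,3Z)-5-hydroxy-2-methylpenta-1,3-dien-1-yl]-3-{[(4-methoxybenzyl)oxy]methyl}furan-2(5H)-one
Conditions: Pd2(dba)3 (5 mol %), AsPh3 (20 mol %), NMP, rt, dark
Reagents that add atoms: none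
Why: Stille coupling of a vinyl iodide and a vinylstannane, stereoretentive at both partners, so that the 2Z,4Z-diene results; zerovalent palladium inserts into the C–I bond at room temperature much faster than it ionises the hindered allylic lactone C6–O bond.

Step 9
Reactants: 16 (5R)-5-[(1Z,3Z)-5-hydroxy-2-methylpenta-1,3-dien-1-yl]-3-{[(4-methoxybenzyl)oxy]methyl}furan-2(5H)-one
Product: 17 (5R)-5-{(1Z)-2-[(2S,3R)-3-(hydroxymethyl)oxiran-2-yl]prop-1-en-1-yl}-3-{[(4-methoxybenzyl)oxy]methyl}furan-2(5H)-one
Conditions: Ti(OiPr)4 (30 mol %), D-(−)-diethyl tartrate (36 mol %), t-BuOOH (decane), 4 Å MS, CH2Cl2, −25 °C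
Reagents that add atoms: tert-butyl hydroperoxide CC(C)(C)OO
Why: Sharpless asymmetric epoxidation: only the alkene allylic to the titanium-bound primary alkoxide (C2=C3) is oxidised, syn addition to the Z-alkene gives the cis-oxirane, and the D-(−)-tartrate ligand selects the face that gives 2R,3S (germacrane numbering) irrespective of the remote C6 centre.

Step 10
Reactants: 17 (5R)-5-{(1Z)-2-[(2S,3R)-3-(hydroxymethyl)oxiran-2-yl]prop-1-en-1-yl}-3-{[(4-methoxybenzyl)oxy]methyl}furan-2(5H)-one
Product: 18 (2S,3S)-3-{(1Z)-1-[(2R)-4-{[(4-methoxybenzyl)oxy]methyl}-5-oxo-2,5-dihydrofuran-2-yl]prop-1-en-2-yl}oxirane-2-carbaldehyde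
Conditions: Dess–Martin periodinane, NaHCO3, CH2Cl2, 0 °C
Reagents that add atoms: none
Why: Dess–Martin oxidation under buffered, non-basic conditions, which avoids epimerisation of the cis-epoxy aldehyde at C2 and of the butenolide at C6.

Step 11
Reactants: 19 dimethyl (2S)-2-hydroxybutanedioate (dimethyl L-malate)
Product: 20 methyl (3S)-3,4-dihydroxybutanoate
Conditions: BH3·SMe2, NaBH4 (5 mol %), THF, 0 °C → rt; MeOH quench
Reagents that add atoms: none
Why: Hydroxyl-directed borane reduction of a malate: the alkoxyborane formed at the free hydroxyl delivers hydride to the neighbouring ester only, and the stereocentre (future C9, from the chiral pool) is not touched.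

Step 12
Reactants: 20 methyl (3S)-3,4-dihydroxybutanoate
Product: 21 methyl (3S)-3,4-bis(triethylsilyloxy)butanoate
Conditions: Et3SiCl (2.3 equiv), imidazole, CH2Cl2, 0 °C
Reagents that add atoms: chlorotriethylsilane CC[Si](Cl)(CC)CC
Why: Silyl ether formation with a silyl chloride and imidazole, done at once on crude 20 to outrun lactonisation; triethylsilyl groups are chosen because the primary one can later be oxidised directly and the secondary one is non-chelating and comes off under mild conditions.

Step 13
Reactants: 21 methyl (3S)-3,4-bis(triethylsilyloxy)butanoate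
Product: 24 methyl (3R)-2-(diethoxyphosphoryl)-3,4-bis(triethylsilyloxy)butanoate (both C2 epimers), via lithium enolate 22 (not isolated), via phosphonite ester 23 (not isolated)
Conditions: LiN(iPr)2 (1.05 equiv), THF, −78 °C; ClP(OEt)2, −78 → 0 °C; 30 % aq. H2O2, 0 °C
Reagents that add atoms: diethyl chlorophosphite CCOP(Cl)OCC; hydrogen peroxide OO
Why: C-Phosphinylation of an ester enolate with a trivalent phosphorus chloride followed by oxidation to the phosphonate; one equivalent of base at −78 °C keeps β-elimination of the silyloxy group slow, and the new centre (C10) is of no consequence because it becomes sp2 in step 14.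

Step 14
Reactants: 24 methyl (3R)-2-(diethoxyphosphoryl)-3,4-bis(triethylsilyloxy)butanoate; 18 (2S,3S)-3-{(1Z)-1-[(2R)-4-{[(4-methoxybenzyl)oxy]methyl}-5-oxo-2,5-dihydrofuran-2-yl]prop-1-en-2-yl}oxirane-2-carbaldehyde
Product: 26 methyl (2E)-2-[(1S)-1,2-bis(triethylsilyloxy)ethyl]-3-[(2R,3S)-3-{(1Z)-1-[(2R)-4-{[(4-methoxybenzyl)oxy]methyl}-5-oxo-2,5-dihydrofuran-2-yl]prop-1-en-2-yl}oxiran-2-yl]prop-2-enoate, via sodium phosphonate 25 (not isolated)
Conditions: 24 (1.3 equiv), NaH (1.2 equiv), THF, 0 °C; then 18, −78 → −20 °C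
Reagents that add atoms: none
Why: Horner–Wadsworth–Emmons olefination with a preformed sodium phosphonate (no free base left to deprotonate C6–H or C2–H): reversible addition should funnel to the alkene with C2 trans to the ester, that is 1(10)E, the tiglate-type geometry of the target.

Step 15
Reactants: 26 the C13-O-(4-methoxybenzyl) bis(triethylsilyl) enoate
Product: 27 methyl (2E)-2-[(1S)-1,2-bis(triethylsilyloxy)ethyl]-3-[(2R,3S)-3-{(1Z)-1-[(2R)-4-(hydroxymethyl)-5-oxo-2,5-dihydrofuran-2-yl]prop-1-en-2-yl}oxiran-2-yl]prop-2-enoate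
Conditions: DDQ, CH2Cl2/pH 7 buffer, 0 °C
Reagents that add atoms: none
Why: Oxidative cleavage of a 4-methoxybenzyl ether by DDQ under buffered conditions, which leaves silyl ethers, oxirane and electron-poor alkenes untouched.

Step 16
Reactants: 27 the C13 allylic alcohol
Product: 28 methyl (2E)-2-[(1S)-1,2-bis(triethylsilyloxy)ethyl]-3-[(2R,3S)-3-{(1Z)-1-[(2R)-4-(bromomethyl)-5-oxo-2,5-dihydrofuran-2-yl]prop-1-en-2-yl}oxiran-2-yl]prop-2-enoate
Conditions: CBr4, PPh3, CH2Cl2, −20 → 0 °C
Reagents that add atoms: carbon tetrabromide BrC(Br)(Br)Br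
Why: Appel bromination of a primary allylic alcohol under neutral conditions, compatible with silyl ethers and oxirane.

Step 17
Reactants: 28 the C13 allylic bromide
Product: 30 methyl (2E)-3-[(2R,3S)-3-{(1Z)-1-[(2R)-4-(bromomethyl)-5-oxo-2,5-dihydrofuran-2-yl]prop-1-en-2-yl}oxiran-2-yl]-2-[(1S)-2-oxo-1-(triethylsilyloxy)ethyl]prop-2-enoate, via alkoxysulfonium chloride 29 (not isolated)
Conditions: (COCl)2, DMSO, CH2Cl2, −78 → −35 °C; iPr2NEt, −78 → −20 °C; used at once
Reagents that add atoms: none
Why: Swern oxidation applied directly to the bis-silyl ether: the activated sulfoxide attacks only the unhindered primary triethylsilyl ether to give 29, which collapses to the aldehyde on addition of the non-nucleophilic base, so that a free C8 alcohol (prone to lactonise on C14) never exists and C9 is not epimerised at low temperature.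

Step 18
Reactants: 30 the open-chain bromo aldehyde
Product: 33 methyl (1(10)E,4Z,2R,3S,6R,7R,8R,9S)-2,3-epoxy-8-hydroxy-9-(triethylsilyloxy)germacra-1(10),4,11(13)-trien-12,6-olid-14-oate (8α-carbinol), via allylchromium species 31 (not isolated), via chromium alkoxide 32 (not isolated)
Conditions: CrCl2 (10 equiv), THF, rt, syringe-pump addition of 30 over 12 h to about 1 mM; aqueous work-up
Reagents that add atoms: none
Why: Two equivalents of CrCl2 reduce the allylic C13–Br bond in two one-electron steps to the allylchromium species 31 (trivalent chromium), which adds through its γ-carbon C7 to the C8 aldehyde in a six-membered Zimmerman–Traxler chair, moving the alkene from C7=C11 to C11=C13 and so unveiling the α-methylene lactone while ring A closes. The closest known reaction type is the Nozaki–Hiyama (chromium Barbier) allylation, precedented both for intermolecular additions of 3-(bromomethyl)furan-2(5H)-ones to aldehydes and for closures of ten-membered germacrane rings from 2-(bromomethyl)acrylate aldehydes. Ring A forms by a 10-exo-trig attack on the carbonyl group, made feasible by the contiguous cis units (C1=C10, oxirane C2–C3, C4=C5) that curl the seven-atom tether so that C8 lies under C7. C7 is set by C6: the aldehyde can reach only the butenolide face anti to the C5 substituent without eclipsing C5–C6–C7–C8, which gives the trans ring fusion (H6 and H7 anti). C8 is set by the ring-locked E-type allyl geometry (C6 trans to C13) with C9 equatorial in the chair, reinforced by the polar Felkin–Anh preference of the non-chelating α-silyloxy group, giving the 7,8-anti/8,9-anti array, that is the (8R) carbinol whose inversion is planned in step 22. The step needs chemoselective reduction of the allylic bromide beside the epoxy enoate and unimolecular capture of 31, secured by the far easier reduction of the activated bromide, by the inertness of esters, lactone and oxiranes to allylchromium reagents, and by slow addition at high dilution.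

Step 19
Reactants: 34 methyl (2Z)-2-methylbut-2-enoate (methyl angelate)
Product: 35 (2Z)-2-methylbut-2-en-1-ol
Conditions: LiAlH4, Et2O, 0 °C
Reagents that add atoms: none
Why: Hydride reduction of an α,β-unsaturated ester to the allylic alcohol with retention of the Z geometry.

Step 20
Reactants: 35 (2Z)-2-methylbut-2-en-1-ol
Product: 36 [(2S,3R)-2,3-dimethyloxiran-2-yl]methanol
Conditions: Ti(OiPr)4 (10 mol %), L-(+)-diethyl tartrate (12 mol %), t-BuOOH, 4 Å MS, CH2Cl2, −20 °C
Reagents that add atoms: tert-butyl hydroperoxide CC(C)(C)OO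
Why: Sharpless asymmetric epoxidation: syn oxygen transfer to the Z-alkene keeps CH2OH and the C4 methyl cis, and L-(+)-tartrate selects the face that gives the 2S,3R epoxy alcohol.

Step 21
Reactants: 36 [(2S,3R)-2,3-dimethyloxiran-2-yl]methanol
Product: 37 (2R,3R)-2,3-dimethyloxirane-2-carboxylic acid
Conditions: RuCl3·xH2O (2 mol %), NaIO4, MeCN/EtOAc/H2O, 0 °C → rt
Reagents that add atoms: water O; sodium periodate [Na+].[O-]I(=O)(=O)=O
Why: Ruthenium tetroxide oxidation (RuCl3/NaIO4) of a 2,3-epoxy alcohol to the glycidic acid, which leaves both oxirane centres untouched (the C2 descriptor changes to R only by priority).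

Step 22
Reactants: 33 the 8α-carbinol; 37 (2R,3R)-2,3-dimethyloxirane-2-carboxylic acid
Product: 38 methyl (1(10)E,4Z,2R,3S,6R,7S,8S,9S)-8-[(2R,3R)-2,3-dimethyloxirane-2-carbonyloxy]-2,3-epoxy-9-(triethylsilyloxy)germacra-1(10),4,11(13)-trien-12,6-olid-14-oate
Conditions: PPh3, DIAD (betaine preformed), toluene, 0 °C; then 37 and 33, 0 °C → rt
Reagents that add atoms: none
Why: Mitsunobu esterification: the secondary, non-allylic C8 carbinol is activated as its oxyphosphonium ion and displaced by the carboxylate of the fairly strong acid 37 in an SN2 process from the β face, which inverts C8 from R to the S configuration of the target and installs the side chain in the same operation; preforming the betaine keeps free phosphine away from the exocyclic methylene.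

Step 23
Reactants: 38 the 9-O-triethylsilyl ether of the target
Product: 39 CNP0291485.1, methyl (1(10)E,4Z,2R,3S,6R,7S,8S,9S)-8-[(2R,3R)-2,3-dimethyloxirane-2-carbonyloxy]-2,3-epoxy-9-hydroxygermacra-1(10),4,11(13)-trien-12,6-olid-14-oate
Conditions: HF·pyridine, pyridine, THF, 0 °C
Reagents that add atoms: none
Why: Fluoride-mediated cleavage of the secondary triethylsilyl ether under buffered, weakly acidic conditions that should spare both oxiranes and suppress O8-to-O9 acyl migration.

**Compound list**

1 | 2-(bromomethyl)prop-2-enoic acid | C=C(CBr)C(=O)O | starting material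
2 | 4-methoxybenzyl alcohol | COc1ccc(CO)cc1 | starting material
3 | sodium 4-methoxybenzyl oxide | [Na+].[O-]Cc1ccc(OC)cc1 | intermediate
4 | 2-{[(4-methoxybenzyl)oxy]methyl}prop-2-enoic acid | C=C(COCc1ccc(OC)cc1)C(=O)O | intermediate
5 | acrolein | C=CC=O | starting material
6 | prop-1-yn-1-ylmagnesium bromide | CC#C[Mg]Br | starting material
7 | rac-hex-1-en-4-yn-3-ol | C=CC(O)C#CC | intermediate
8 | sodium vinylalanate (five-membered O–Al–C4 ring) | [Na+].COCCO[Al-]1(OCCOC)OC(C=C)C=C1C | intermediate
9 | rac-(4Z)-5-iodohexa-1,4-dien-3-ol | C=CC(O)/C=C(/C)I | intermediate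
10 | (3S,4Z)-5-iodohexa-1,4-dien-3-ol | O[C@@H](C=C)/C=C(/C)I | intermediate
11 | (3S,4Z)-5-iodohexa-1,4-dien-3-yl 2-{[(4-methoxybenzyl)oxy]methyl}prop-2-enoate | C=C(COCc1ccc(OC)cc1)C(=O)O[C@@H](C=C)/C=C(/C)I | intermediate
12 | (5S)-5-[(1Z)-2-iodoprop-1-en-1-yl]-3-{[(4-methoxybenzyl)oxy]methyl}furan-2(5H)-one | COc1ccc(COCC2=C[C@H](OC2=O)/C=C(/C)I)cc1 | intermediate
13 | prop-2-yn-1-ol | C#CCO | starting material
14 | lithium vinylalanate (five-membered O–Al–C ring) | [Li+].[H][Al-]1([H])OCC=C1 | intermediate
15 | (2Z)-3-(tributylstannyl)prop-2-en-1-ol | OC/C=C\[Sn](CCCC)(CCCC)CCCC | intermediate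
16 | (5R)-5-[(1Z,3Z)-5-hydroxy-2-methylpenta-1,3-dien-1-yl]-3-{[(4-methoxybenzyl)oxy]methyl}furan-2(5H)-one | COc1ccc(COCC2=C[C@H](OC2=O)/C=C(/C)\C=C/CO)cc1 | intermediate
17 | (5R)-5-{(1Z)-2-[(2S,3R)-3-(hydroxymethyl)oxiran-2-yl]prop-1-en-1-yl}-3-{[(4-methoxybenzyl)oxy]methyl}furan-2(5H)-one | COc1ccc(COCC2=C[C@H](OC2=O)/C=C(/C)[C@@H]3O[C@@H]3CO)cc1 | intermediate
18 | (2S,3S)-3-{(1Z)-1-[(2R)-4-{[(4-methoxybenzyl)oxy]methyl}-5-oxo-2,5-dihydrofuran-2-yl]prop-1-en-2-yl}oxirane-2-carbaldehyde | COc1ccc(COCC2=C[C@H](OC2=O)/C=C(/C)[C@@H]3O[C@@H]3C=O)cc1 | intermediate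
19 | dimethyl (2S)-2-hydroxybutanedioate | COC(=O)C[C@H](O)C(=O)OC | starting material
20 | methyl (3S)-3,4-dihydroxybutanoate | COC(=O)C[C@H](O)CO | intermediate
21 | methyl (3S)-3,4-bis(triethylsilyloxy)butanoate | COC(=O)C[C@H](O[Si](CC)(CC)CC)CO[Si](CC)(CC)CC | intermediate
22 | lithium enolate of 21 | [Li+].COC([O-])=C[C@H](O[Si](CC)(CC)CC)CO[Si](CC)(CC)CC | intermediate
23 | methyl (3R)-2-(diethoxyphosphanyl)-3,4-bis(triethylsilyloxy)butanoate (C2 epimers) | COC(=O)C(P(OCC)OCC)[C@H](O[Si](CC)(CC)CC)CO[Si](CC)(CC)CC | intermediate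
24 | methyl (3R)-2-(diethoxyphosphoryl)-3,4-bis(triethylsilyloxy)butanoate (C2 epimers) | COC(=O)C(P(=O)(OCC)OCC)[C@H](O[Si](CC)(CC)CC)CO[Si](CC)(CC)CC | intermediate
25 | sodium salt of 24 | [Na+].COC(=O)[C-](P(=O)(OCC)OCC)[C@H](O[Si](CC)(CC)CC)CO[Si](CC)(CC)CC | intermediate
26 | open-chain enoate, C13-OPMB, O8- and O9-triethylsilyl (2R,3S,6R,9S; 1(10)E,4Z) | COc1ccc(COCC2=C[C@H](OC2=O)/C=C(/C)[C@@H]3O[C@@H]3/C=C(/C(=O)OC)[C@H](O[Si](CC)(CC)CC)CO[Si](CC)(CC)CC)cc1 | intermediate
27 | open-chain enoate, C13-OH (2R,3S,6R,9S; 1(10)E,4Z) | OCC1=C[C@H](OC1=O)/C=C(/C)[C@@H]2O[C@@H]2/C=C(/C(=O)OC)[C@H](O[Si](CC)(CC)CC)CO[Si](CC)(CC)CC | intermediate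
28 | open-chain enoate, C13-Br (2R,3S,6R,9S; 1(10)E,4Z) | BrCC1=C[C@H](OC1=O)/C=C(/C)[C@@H]2O[C@@H]2/C=C(/C(=O)OC)[C@H](O[Si](CC)(CC)CC)CO[Si](CC)(CC)CC | intermediate
29 | C8-O-dimethylsulfonium chloride of the bromide | [Cl-].BrCC1=C[C@H](OC1=O)/C=C(/C)[C@@H]2O[C@@H]2/C=C(/C(=O)OC)[C@H](O[Si](CC)(CC)CC)CO[S+](C)C | intermediate
30 | open-chain C13 bromide C8 aldehyde (2R,3S,6R,9S; 1(10)E,4Z) | BrCC1=C[C@H](OC1=O)/C=C(/C)[C@@H]2O[C@@H]2/C=C(/C(=O)OC)[C@H](O[Si](CC)(CC)CC)C=O | intermediate
31 | C13 allylchromium dichloride of 30 | Cl[Cr](Cl)CC1=C[C@H](OC1=O)/C=C(/C)[C@@H]2O[C@@H]2/C=C(/C(=O)OC)[C@H](O[Si](CC)(CC)CC)C=O | intermediate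
32 | O8 chromium dichloride alkoxide of 33 | C=C1C(=O)O[C@@H]2/C=C(/C)[C@@H]3O[C@@H]3/C=C(/C(=O)OC)[C@H](O[Si](CC)(CC)CC)[C@H](O[Cr](Cl)Cl)[C@@H]12 | intermediate
33 | bicyclic 8α-carbinol, 9-O-triethylsilyl (2R,3S,6R,7R,8R,9S) | C=C1C(=O)O[C@@H]2/C=C(/C)[C@@H]3O[C@@H]3/C=C(/C(=O)OC)[C@H](O[Si](CC)(CC)CC)[C@H](O)[C@@H]12 | intermediate
34 | methyl (2Z)-2-methylbut-2-enoate | C/C=C(/C)C(=O)OC | starting material
35 | (2Z)-2-methylbut-2-en-1-ol | C/C=C(/C)CO | intermediate
36 | [(2S,3R)-2,3-dimethyloxiran-2-yl]methanol | OC[C@]1(C)O[C@@H]1C | intermediate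
37 | (2R,3R)-2,3-dimethyloxirane-2-carboxylic acid | OC(=O)[C@]1(C)O[C@@H]1C | intermediate
38 | 9-O-triethylsilyl ether of the target (2R,3S,6R,7S,8S,9S,2′R,3′R) | C=C1C(=O)O[C@@H]2/C=C(/C)[C@@H]3O[C@@H]3/C=C(/C(=O)OC)[C@H](O[Si](CC)(CC)CC)[C@@H](OC(=O)[C@]3(C)O[C@@H]3C)[C@@H]12 | intermediate
39 | CNP0291485.1 (2R,3S,6R,7S,8S,9S,2′R,3′R; 1(10)E,4Z) | C=C1C(=O)O[C@@H]2/C=C(/C)[C@@H]3O[C@@H]3/C=C(/C(=O)OC)[C@H](O)[C@@H](OC(=O)[C@]3(C)O[C@@H]3C)[C@@H]12 | target

**Step count**

- Total step count: 23.
- Longest linear sequence: 15 steps (steps 2–6, 8–10, 14–18, 22, 23).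

**Three steps most likely to fail**

1. **Step 18.**
   - *Risk:* The slow ten-membered closure may let intermolecular coupling, protonolysis of the allylchromium species or reductive opening of the epoxy enoate compete. The strain of the forming ring may also force a boat-type or C9-axial transition state, which would erode or reverse the facial selectivity at the aldehyde.
   - *Fallback (sets out from 30, comes back at 38):* The endgame is made stereoconvergent instead of depending on one C8 epimer. The closure of 30 is accepted as a mixture and the epimers are separated. 33 goes on through step 22. The (8S)-carbinol F1 is acylated with retention by 37 through a mixed anhydride (2-methyl-6-nitrobenzoic anhydride, DMAP, CH2Cl2, rt). Both epimers then meet at 38.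

2. **Step 22.**
   - *Risk:* The hindered C8 oxyphosphonium ion may collapse by elimination towards C7, giving a conjugated diene lactone. Carboxylate may attack at phosphorus, which leads to retention. Free phosphine may add to the exocyclic methylene.
   - *Fallback (sets out from 33, comes back at 38):* Inversion by substitution is replaced by an oxidation–reduction sequence. Dess–Martin oxidation of 33 gives the 8-ketone F2, which is reduced at once under Luche conditions (NaBH4, CeCl3·7H2O, MeOH, −78 °C). Felkin–Anh attack anti to the C9 silyloxy group should give the 8,9-syn (8S)-carbinol F1. F1 is then esterified with retention by 37 (2-methyl-6-nitrobenzoic anhydride, DMAP) to 38.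

3. **Step 14.**
   - *Risk:* The phosphonate carbanion may lose silanolate by β-elimination. It may act as a base on C6–H of the butenolide. With its branched α-substituent it may also give poor control of the alkene geometry.
   - *Fallback (sets out from 18, comes back at 26):* The C1=C10 and C9–C10 bonds are made in two separate events.
     - 18 is olefinated with Ph3P=C(I)CO2Me, made in the flask from methyl (triphenylphosphoranylidene)acetate and N-iodosuccinimide over K2CO3. This gives the (Z)-α-iodo enoate F3.
     - Ethylene glycol is monosilylated (Et3SiCl, imidazole) to 2-(triethylsilyloxy)ethanol F4 and oxidised (Dess–Martin periodinane) to 2-(triethylsilyloxy)acetaldehyde F5.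
     - Nozaki–Hiyama–Kishi coupling of F3 with F5 (CrCl2, NiCl2 cat., chiral sulfonamide–oxazoline ligand for reagent control at C9) keeps the alkene geometry and gives the (9S)-allylic alcohol F6.
     - Silylation of F6 (Et3SiOTf, 2,6-lutidine) gives 26.

**Further compounds**

F1 | step 18 | bicyclic 8β-carbinol, 9-O-triethylsilyl (2R,3S,6R,7R,8S,9S) | C=C1C(=O)O[C@@H]2/C=C(/C)[C@@H]3O[C@@H]3/C=C(/C(=O)OC)[C@H](O[Si](CC)(CC)CC)[C@@H](O)[C@@H]12
F2 | step 22 | bicyclic 8-ketone, 9-O-triethylsilyl | C=C1C(=O)O[C@@H]2/C=C(/C)[C@@H]3O[C@@H]3/C=C(/C(=O)OC)[C@H](O[Si](CC)(CC)CC)C(=O)[C@@H]12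
F3 | step 14 | methyl (2Z)-2-iodo-3-[(2R,3S)-3-{(1Z)-1-[(2R)-4-{[(4-methoxybenzyl)oxy]methyl}-5-oxo-2,5-dihydrofuran-2-yl]prop-1-en-2-yl}oxiran-2-yl]prop-2-enoate | COc1ccc(COCC2=C[C@H](OC2=O)/C=C(/C)[C@@H]3O[C@@H]3/C=C(/C(=O)OC)I)cc1
F4 | step 14 | 2-(triethylsilyloxy)ethanol | OCCO[Si](CC)(CC)CC
F5 | step 14 | 2-(triethylsilyloxy)acetaldehyde | O=CCO[Si](CC)(CC)CC
F6 | step 14 | open-chain enoate with free (9S)-hydroxyl, C8-O-triethylsilyl, C13-OPMB | COc1ccc(COCC2=C[C@H](OC2=O)/C=C(/C)[C@@H]3O[C@@H]3/C=C(/C(=O)OC)[C@H](O)CO[Si](CC)(CC)CC)cc1
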